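The midnight run, charged with 0.13 M of solid substrate, made target per litre about as fast as the winter run with 0.20 M. Midnight's last reading gives 0.210 mM min⁻¹ and winter's gives 0.224 mM min⁻¹, a gap the scatter of 0.5 percentage points on each reading can cover. We call this the take: target, solid product included, made per litre per minute.

| flask | solid substrate | gas | remark | time |
|---|---|---|---|---|
| winter | 0.20 M | 17 mM (held) | the very flask that is asked about, followed so far |  |
| midnight | 0.13 M | 17 mM (held) | run made earlier |  |
| flask | 0.20 M | 17 mM (held) |  | 2.0 h |

- winter (time / min: target / %, solid product / %): 4.00: 0.9, 0.9; 6.00: 1.7, 0; 10.0: 1.5, 0.1; 20.0: 2.5, 0.5; 30.0: 3.1, 0; 50.0: 5.6, 0.3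
- midnight (time / min: target / %, solid product / %): 6.00: 1.8, 0.7; 12.0: 2.6, 0; 20.0: 3.7, 0; 30.0: 5.1, 0; 50.0: 8.1, 0.2; 80.0: 12.9, 1.2

(scatter of a reading: 0.5 percentage points)

- target and solid product together at 2.0 h, in percent of the solid substrate charged
- concentration of dissolved substrate in solution at 2.0 h, in percent of saturation

- amounts and yields of target count solid product too
- given per volume of solution although it is solid: solid substrate, solid product
- the numbers in the tables scatter by 0.5 percentage points (one standard deviation)
- at the start none of the solid substrate is in solution
- at the start none of the gas is in solution
- dissolved substrate means what is dissolved; the solid is not counted in it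

The bench rule for a stirred slurry is that the pace per litre stays fixed while solid lies in the flask, which is zero order in the solid. So we count turnovers: take times time, divided by the charge, is the share of the charge turned into target. For the winter flask at 2.0 h this gives 12.6%.

The rule's border is where the solid is gone. The charge divided by the take puts it at 15.9 h, later than the asked time. That is a latest place and no estimate of the border: the readings follow target and solid product, and any other use of the substrate brings the border forward. While the take stays steady with solid present, we expect dissolved substrate close to saturation.

The forecast gave 13%, a little above our figure, and 95%, on the ground that “the absolute rate does not depend on the solid loading”. The flask gives 12.7% and 99.3%.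

    solid substrate ⇌ dissolved substrate, rate k1*(cs1 - [dissolved substrate]) while solid is left; crystals form when [dissolved substrate] > cs1 (solubility = 36.0 mM, k = 2.60 min⁻¹)
    dissolved substrate + partner → target (k = 6.20 L mol⁻¹ min⁻¹)
    partner → side product (k = 2.10 min⁻¹)
    solid product ⇌ target, rate k4*(cs4 - [target]) while solid is left; crystals form when [target] > cs4 (solubility = 39.0 mM, k = 19.0 min⁻¹)
    gas ⇌ partner, rate k5*(csat - [partner]) (kL = 0.670 min⁻¹)
    target ⇌ isomer of the product (K = 2.30, k = 0.410 min⁻¹)
    partner → decomposed reagent (k = 0.720 min⁻¹)

Read back, that yield is a take of 0.212 mM min⁻¹, close to the 0.210 mM min⁻¹ from the midnight run. A neighbouring flask differs from the asked flask in one setting, with 0.50 M of solid substrate. The same count, the take times 2.0 h over this larger charge, gives 5.04%. Counted on the take, the latest place of its border is 39.7 h, again later than the asked time. That neighbouring flask gives 5.09%, which is a take of 0.212 mM min⁻¹, and at 2.00 h it still holds 76.6% of its charge as solid.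

(The runs come from a simulation for substances that don't exist; noise was put on by code.)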